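## Structural features

Eduesmine is a single oxolane ring (O1, C2 to C5) that carries a 4-hydroxy-3-methoxyphenyl ring on C2 and on C5 and a hydroxymethyl arm on C3 and on C4. The four ring carbons are contiguous stereocentres, all S, with the pattern 2,3-cis, 3,4-trans, 4,5-cis, so the two aryl groups are trans to each other and a twofold axis runs through O1 and the midpoint of C3–C4. Both ring C–O bonds are benzylic ethers para to a free phenol: acid can ionise them and base can open them through a quinone methide, and either event would epimerise C2 or C5. The real difficulty is that each aryl group is cis to the hydroxymethyl arm on the neighbouring carbon, the less stable arrangement, while the two halves lie on opposite faces; neither equilibration nor addition to the open face of a ring that already holds one half gives this. The key step exploits the O1–C5–C4–C3 edge: the cis pair C5-aryl and C4-CH2O has the geometry of a (Z)-cinnamyl alcohol, C3 with its exocyclic carbon is a carbene carbon bearing an ester carbonyl, and C2 with its aryl group and O1 is an aroyl group. The ester that tethers carbene and alkene therefore becomes a lactone bridging exactly the two arms, and no tether atom is lost.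

## Logic of the disconnections

14 from 13: the two phenolic O–H bonds are traced back to aryl O–S bonds. The sulfonate groups make both arenes poor donors, so the benzylic ring bonds cannot ionise in any earlier step, and removing them last means the sensitive p-hydroxybenzyl ether exists only in the final flask. The forward step must cleave two aryl sulfonates without opening the benzylic ether.

13 from 12: the C2–H and C3–H bonds are cut, giving a C2=C3 enol ether. Making both centres in one cis addition is the only way to put the C2 aryl trans to the C5 aryl and the C3 arm trans to the C4 arm together. The demand is heavy: both hydrogens must arrive on the face that already carries the C4 arm and the C5 aryl, so the C4 hydroxyl has to steer the metal.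

12 from 11: the two C–H bonds of the C3 carbinol are cut and the C4 oxygen is reconnected to that carbon as a lactone. This returns the product of the annulation directly and stores the enol ether as a stable vinylogous carbonate. The forward step is a lactone-to-diol reduction that must leave the aryl sulfonates and the enol ether alone.

11 from 9 through 10: O1–C5 and C3–C4 are cut. This removes the ring and both stereocentres at once and leads to an acyclic diazo ester with no stereocentre. In the forward direction the C3–C5 bond of 10 is made and broken again. The forward step needs stereospecific syn addition to the (Z)-alkene, face control by a chiral dirhodium carboxylate, and ring expansion with retention at C5.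

9 from 8: the C=N2 bond is cut; diazo transfer to an active methylene is routine.

8 from 7 and 5: the acyl–oxygen bond of the ester is cut. This separates the two aryl halves. The forward ester exchange must not isomerise the (Z)-alkene.

7 from 2 and 6: the bond between the ketone carbon and its α-carbon is cut. A base-free homologation of an aldehyde with the diazo ester is chosen over a base-mediated acylation of a methyl ketone, because the methyl protons of an aryl methanesulfonate are about as acidic as those of an aryl ketone and their removal leads to loss of the sulfonate as sulfene.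

5 from 4, and 4 from 2 and 3: the carbinol C–H bonds are cut back to an ester, then the C4=C5 alkene is cut. The same aldehyde thus serves both halves, which saves a separate aryl halide, an alkyne and a semi-hydrogenation. The demand is high (Z)-selectivity in the olefination, since the alkene geometry becomes the 4,5-cis relation.

2 from 1: the aryl O–S bond is cut, leaving a cheap phenolic aldehyde.

## Other disconnections considered

Alternative 1: The cut is at the two aryl–ring bonds, C2–aryl and C5–aryl, leaving the intact oxolane diamide A1 and two equivalents of the aryl iodide A2. In the forward step Pd(OAc)2 with AgOAc would metalate, under direction by each quinolin-8-yl amide, the ring methylene C–H that is β and cis to that amide; oxidative addition of A2 and reductive elimination, twice, would give A3.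
- In its favour: the palladacycle is a cis-fused five-membered ring, so each aryl must enter cis to its own amide, and with the amides trans this alone gives the whole 2,3-cis, 3,4-trans, 4,5-cis pattern. The twofold symmetry of the target is used.
- Against it here: the absolute configuration has to be brought in with A1, by resolution or a separate asymmetric synthesis. Two arylations on one small ring must both go to completion at high temperature with stoichiometric silver. The protons at C3 and C4 are α to an amide and may epimerise. The two robust amides must afterwards be activated and reduced to hydroxymethyl groups.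
- Comparison: on step count this alternative is the better one (about six steps from A1 against ten). On relative control at C2 and C5 it is at least the equal of the chosen plan, because both aryl centres are set by the same intramolecular metalation, whereas the chosen plan relies on a directed hydrogenation for C2. The chosen plan is preferred because it creates the absolute configuration by catalysis from achiral material and needs no auxiliary removal.

Alternative 2: The cut is at C2–C3 and C4–C5, and O1 is left to be closed last. In the forward step the symmetric diether A4 is lithiated at both benzylic carbons by t-BuLi in the presence of a chiral bis(oxazoline), and each carbanion undergoes a [2,3]-Wittig shift onto the nearer alkene to give diol A5.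
- In its favour: both C–C bonds and all four stereocentres would arise in one flask from an achiral substrate made in very few steps, and the (E)-geometry is relayed into each half through an envelope transition state. In bond-forming economy this is the better plan.
- Against it here: the second shift must be steered by the ligand against the centres already present. The aryl silyl ethers invite ortho-lithiation and retro-Brook silyl migration, and the [1,2]-shift competes. Most seriously, A5 has both carbinol carbons in the configuration of the target, so the oxolane must be closed with retention at the benzylic carbon that is substituted; an SN2 closure inverts it and an ionising closure favours the more stable trans arrangement. The two vinyl groups must then be cleaved by ozonolysis next to electron-rich arenes.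
- Comparison: the step count is about equal to the chosen plan or slightly lower. Stereocontrol at the ring closure is weaker than in the chosen plan, where the O1–C5 bond is formed by a double inversion of defined outcome.

Alternative 3: The cut is at O1–C2 and at the bond from C3 to its exocyclic carbon. In the forward step PdCl2(MeCN)2 (divalent palladium) activates the alkyne of A6, the C5 hydroxyl attacks the aryl-bearing alkyne carbon in a 5-endo-dig closure, the vinylpalladium inserts carbon monoxide A7, and methoxycarbonylation releases ester A8 and zerovalent palladium, which p-benzoquinone reoxidises.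
- In its favour: A8 has the same dihydrofuran-3-carbonyl pattern as 11, so the endgame is shared and the cyclisation mechanism is as well precedented as either half of the chosen key step (equal). In A8 the C4 arm (silyl ether) and the C3 arm (ester) are differentiated, so the C4 hydroxyl could be unveiled alone as the directing group before reduction to A9; on this point the alternative is better than 11, whose two arms become hydroxyls together.
- Against it here: the key step creates no stereocentre. C4 and C5 must already be present, enantiopure and diastereomerically pure, in A6, which costs a separate stereoselective construction. A free benzylic alcohol can be oxidised under divalent palladium and benzoquinone. Phenol benzyl ethers would have to be removed by hydrogenolysis next to two benzylic ring C–O bonds.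
- Comparison: step economy is probably worse, and the chosen plan makes C4, C5 and the ring in a single step from achiral material.

Key step: step 7

Assumption: Rh2(PTTL)4, dirhodium tetrakis[N-phthaloyl-tert-leucinate], is taken as whichever enantiomer attacks the alkene face that gives (1R,5S,6S)-10.

## Route

Step 1
Reactants: 1 vanillin (4-hydroxy-3-methoxybenzaldehyde)
Product: 2 4-formyl-2-methoxyphenyl methanesulfonate
Conditions: MsCl, Et3N, CH2Cl2, 0 °C to rt
Reagents that add atoms: methanesulfonyl chloride, CS(=O)(=O)Cl
Why: O-sulfonylation of a phenol; the aldehyde is inert, and the electron-withdrawing mesylate is the spectator group that later keeps both benzylic positions from ionising.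

Step 2
Reactants: 2 4-formyl-2-methoxyphenyl methanesulfonate; 3 methyl 2-[bis(2,2,2-trifluoroethoxy)phosphoryl]acetate
Product: 4 methyl (2Z)-3-[4-(methanesulfonyloxy)-3-methoxyphenyl]prop-2-enoate
Conditions: 3, KN(SiMe3)2, 18-crown-6, THF, −78 °C; then 2
Reagents that add atoms: none
Why: Still–Gennari variant of the Horner–Wadsworth–Emmons olefination; with the electron-poor phosphonate and a crown-complexed potassium ion, elimination from the kinetic adduct outruns its equilibration, so an aromatic aldehyde should give the (Z)-enoate. The phosphonate anion is formed before the aldehyde is added, so no free amide base meets the mesylate.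

Step 3
Reactants: 4 methyl (2Z)-3-[4-(methanesulfonyloxy)-3-methoxyphenyl]prop-2-enoate
Product: 5 4-[(1Z)-3-hydroxyprop-1-en-1-yl]-2-methoxyphenyl methanesulfonate
Conditions: i-Bu2AlH, CH2Cl2, −78 °C; aq. potassium sodium tartrate
Reagents that add atoms: none
Why: 1,2-reduction of an α,β-unsaturated ester to the allylic alcohol with i-Bu2AlH; the alkene geometry and the aryl mesylate should not be affected at low temperature.

Step 4
Reactants: 2 4-formyl-2-methoxyphenyl methanesulfonate; 6 ethyl diazoacetate
Product: 7 ethyl 3-[4-(methanesulfonyloxy)-3-methoxyphenyl]-3-oxopropanoate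
Conditions: NbCl5 (5 mol %), CH2Cl2, rt
Reagents that add atoms: none
Why: Roskamp reaction; the Lewis-acid-activated aldehyde is attacked by the diazo carbon and a 1,2-hydride shift with loss of N2 gives the β-keto ester without any base, which spares the mesylate.

Step 5
Reactants: 7 ethyl 3-[4-(methanesulfonyloxy)-3-methoxyphenyl]-3-oxopropanoate; 5 4-[(1Z)-3-hydroxyprop-1-en-1-yl]-2-methoxyphenyl methanesulfonate
Product: 8 (2Z)-3-[4-(methanesulfonyloxy)-3-methoxyphenyl]prop-2-en-1-yl 3-[4-(methanesulfonyloxy)-3-methoxyphenyl]-3-oxopropanoate
Conditions: DMAP (10 mol %), toluene, reflux, 4 Å molecular sieves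
Reagents that add atoms: none
Why: DMAP-catalysed transesterification of a β-keto ester through the acylketene; removal of ethanol drives it, and neither the (Z)-alkene nor the mesylates should react.

Step 6
Reactants: 8 (2Z)-3-[4-(methanesulfonyloxy)-3-methoxyphenyl]prop-2-en-1-yl 3-[4-(methanesulfonyloxy)-3-methoxyphenyl]-3-oxopropanoate
Product: 9 (2Z)-3-[4-(methanesulfonyloxy)-3-methoxyphenyl]prop-2-en-1-yl 2-diazo-3-[4-(methanesulfonyloxy)-3-methoxyphenyl]-3-oxopropanoate
Conditions: 4-acetamidobenzenesulfonyl azide, Et3N, MeCN, 0 °C to rt
Reagents that add atoms: 4-acetamidobenzenesulfonyl azide, CC(=O)Nc1ccc(cc1)S(=O)(=O)N=[N+]=[N-]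
Why: Regitz diazo transfer to the active methylene of a β-keto ester; the mild amine base does not endanger the mesylates.

Step 7
Reactants: 9 (2Z)-3-[4-(methanesulfonyloxy)-3-methoxyphenyl]prop-2-en-1-yl 2-diazo-3-[4-(methanesulfonyloxy)-3-methoxyphenyl]-3-oxopropanoate
Product: 11 (3aS,4S)-4,6-bis[4-(methanesulfonyloxy)-3-methoxyphenyl]-3a,4-dihydro-1H,3H-furo[3,4-c]furan-1-one, via aroylcyclopropane lactone 10 (not isolated)
Conditions: Rh2(PTTL)4 (1 mol %, using the enantiomer that gives (1R,5S,6S)-10), PhCF3, 0 °C to rt, slow addition of 9; then DABCO (30 mol %), DMSO, 100 °C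
Reagents that add atoms: none
Why: Rh2(PTTL)4 takes N2 out of 9 and the electrophilic dirhodium carbene adds to the tethered (Z)-alkene in one concerted, asynchronous step, closing the γ-lactone (carbene carbon to the nearer alkene carbon, five-membered ring, exo mode) and the cyclopropane together to give 10; the closest known reaction type is the catalytic asymmetric intramolecular cyclopropanation of allyl α-diazo-β-keto esters. The absolute configuration of the ring-fusion carbon (C4 of the target) is set by the chiral carboxylate ligands, which choose the alkene face, and the benzylic carbon (C5) is set relative to it by the (Z)-geometry, because syn addition keeps aryl and CH2O cis. DABCO then opens 10 by SN2 attack at the benzylic cyclopropane carbon with inversion, the leaving group being the enolate of the aroyl lactone, and the ketone oxygen of that enolate displaces the ammonium group in a 5-exo-tet closure with a second inversion; this is the amine-catalysed Cloke–Wilson rearrangement of aroyl cyclopropanes. The two inversions add up to retention at C5, so the oxolane closes as the 4,5-dihydrofuran with the C5 aryl still cis to the lactone CH2, and C4 is never touched. Only the ketone oxygen can close, because closure through the lactone carbonyl oxygen would put a double bond at a bridgehead. The step needs chemoselectivity for cyclopropanation, face selectivity at the alkene and fidelity at the benzylic carbon: the five-atom tether and the (Z)-alkene secure the first and the cis relation, the catalyst the second, and the two aryl mesylates, which make both arenes poor donors, keep the benzylic carbon from ionising in either stage.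

Step 8
Reactants: 11 (3aS,4S)-4,6-bis[4-(methanesulfonyloxy)-3-methoxyphenyl]-3a,4-dihydro-1H,3H-furo[3,4-c]furan-1-one
Product: 12 {(4S,5S)-2,5-bis[4-(methanesulfonyloxy)-3-methoxyphenyl]-4,5-dihydrofuran-3,4-diyl}dimethanol
Conditions: i-Bu2AlH (4 equiv), CH2Cl2, −78 to −40 °C; aq. potassium sodium tartrate
Reagents that add atoms: none
Why: i-Bu2AlH reduction of a lactone past the lactol to the diol; the carbonyl is a vinylogous carbonate and is reduced in 1,2-fashion, the enol ether and aryl mesylates are inert to the hydride, and the neutral tartrate work-up avoids ionising the new allylic alcohol.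

Step 9
Reactants: 12 {(4S,5S)-2,5-bis[4-(methanesulfonyloxy)-3-methoxyphenyl]-4,5-dihydrofuran-3,4-diyl}dimethanol
Product: 13 {(2S,3S,4S,5S)-2,5-bis[4-(methanesulfonyloxy)-3-methoxyphenyl]oxolane-3,4-diyl}dimethanol
Conditions: [Ir(cod)(PCy3)(py)]PF6 (10 mol %), H2 (1 atm), CH2Cl2, 0 °C to rt
Reagents that add atoms: none
Why: Hydroxyl-directed homogeneous hydrogenation with cationic iridium; the C4 hydroxymethyl is the only hydroxyl fixed on one face, and when it binds the metal both hydrogens are delivered cis to it. This sets C3 (arm trans to the C4 arm) and C2 (aryl cis to the C3 arm and trans to the C5 aryl), the opposite of what addition to the open face would give.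

Step 10
Reactants: 13 {(2S,3S,4S,5S)-2,5-bis[4-(methanesulfonyloxy)-3-methoxyphenyl]oxolane-3,4-diyl}dimethanol
Product: 14 eduesmine, 4,4'-[(2S,3S,4S,5S)-3,4-bis(hydroxymethyl)oxolane-2,5-diyl]bis(2-methoxyphenol)
Conditions: KOH, MeOH/H2O, 50 °C; then aq. NH4Cl
Reagents that add atoms: none
Why: Hydroxide cleaves aryl methanesulfonates at sulfur and leaves alcohols and alkyl ethers alone; the moderate temperature is chosen so that the phenoxide does not open the benzylic ether.

## Compound list

1 | vanillin (4-hydroxy-3-methoxybenzaldehyde) | COc1cc(C=O)ccc1O | starting material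
2 | 4-formyl-2-methoxyphenyl methanesulfonate | COc1cc(C=O)ccc1OS(C)(=O)=O | intermediate
3 | methyl 2-[bis(2,2,2-trifluoroethoxy)phosphoryl]acetate | COC(=O)CP(=O)(OCC(F)(F)F)OCC(F)(F)F | starting material
4 | methyl (2Z)-3-[4-(methanesulfonyloxy)-3-methoxyphenyl]prop-2-enoate | COC(=O)/C=C\c1ccc(OS(C)(=O)=O)c(OC)c1 | intermediate
5 | 4-[(1Z)-3-hydroxyprop-1-en-1-yl]-2-methoxyphenyl methanesulfonate | COc1cc(/C=C\CO)ccc1OS(C)(=O)=O | intermediate
6 | ethyl diazoacetate | CCOC(=O)C=[N+]=[N-] | starting material
7 | ethyl 3-[4-(methanesulfonyloxy)-3-methoxyphenyl]-3-oxopropanoate | CCOC(=O)CC(=O)c1ccc(OS(C)(=O)=O)c(OC)c1 | intermediate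
8 | (2Z)-3-[4-(methanesulfonyloxy)-3-methoxyphenyl]prop-2-en-1-yl 3-[4-(methanesulfonyloxy)-3-methoxyphenyl]-3-oxopropanoate | COc1cc(/C=C\COC(=O)CC(=O)c2ccc(OS(C)(=O)=O)c(OC)c2)ccc1OS(C)(=O)=O | intermediate
9 | (2Z)-3-[4-(methanesulfonyloxy)-3-methoxyphenyl]prop-2-en-1-yl 2-diazo-3-[4-(methanesulfonyloxy)-3-methoxyphenyl]-3-oxopropanoate | COc1cc(/C=C\COC(=O)C(=[N+]=[N-])C(=O)c2ccc(OS(C)(=O)=O)c(OC)c2)ccc1OS(C)(=O)=O | intermediate
10 | (1R,5S,6S)-1-[4-(methanesulfonyloxy)-3-methoxybenzoyl]-6-[4-(methanesulfonyloxy)-3-methoxyphenyl]-3-oxabicyclo[3.1.0]hexan-2-one (6-aryl cis to C4H2, not isolated) | O=C1OC[C@H]2[C@@H](c3ccc(OS(C)(=O)=O)c(OC)c3)[C@@]12C(=O)c1ccc(OS(C)(=O)=O)c(OC)c1 | intermediate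
11 | (3aS,4S)-4,6-bis[4-(methanesulfonyloxy)-3-methoxyphenyl]-3a,4-dihydro-1H,3H-furo[3,4-c]furan-1-one | COc1cc(ccc1OS(C)(=O)=O)C=1O[C@H](c3ccc(OS(C)(=O)=O)c(OC)c3)[C@@H]2COC(=O)C2=1 | intermediate
12 | {(4S,5S)-2,5-bis[4-(methanesulfonyloxy)-3-methoxyphenyl]-4,5-dihydrofuran-3,4-diyl}dimethanol | COc1cc(ccc1OS(C)(=O)=O)C=1O[C@H](c2ccc(OS(C)(=O)=O)c(OC)c2)[C@H](CO)C=1CO | intermediate
13 | {(2S,3S,4S,5S)-2,5-bis[4-(methanesulfonyloxy)-3-methoxyphenyl]oxolane-3,4-diyl}dimethanol | COc1cc(ccc1OS(C)(=O)=O)[C@H]1O[C@H](c2ccc(OS(C)(=O)=O)c(OC)c2)[C@H](CO)[C@H]1CO | intermediate
14 | eduesmine, 4,4'-[(2S,3S,4S,5S)-3,4-bis(hydroxymethyl)oxolane-2,5-diyl]bis(2-methoxyphenol) | COc1cc([C@H]2O[C@H](c3ccc(O)c(OC)c3)[C@H](CO)[C@H]2CO)ccc1O | target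

## Step count and least certain steps

Total step count: 10. Longest linear sequence: 9 steps (steps 1, 2, 3, 5, 6, 7, 8, 9, 10).

Step 7 (key step). The most likely failure is insufficient face selectivity, possibly with partial loss of the cis relation. A carbene flanked by two carbonyl groups is very electrophilic, its transition state with the styrenyl alkene is early, and a stepwise, zwitterionic addition would let the benzylic carbon rotate. The fallback gives up catalyst control of the absolute configuration. Setting out from 9, the decomposition is run with the achiral, robust Rh2(esp)2, dirhodium bis(α,α,α′,α′-tetramethyl-1,3-benzenedipropionate), followed by the same DABCO stage. This should give 11 as a racemate with its mirror image, the (3aR,4R)-lactone F1. The two are separated by preparative chromatography on a chiral stationary phase, which is practical for a neutral, UV-active lactone. The route is rejoined at 11.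

Step 9. The most likely failure is poor facial selectivity. The allylic hydroxyl on the C3 arm lies in the alkene plane, can bind iridium on either side, and would then steer hydrogen to the open face, giving the all-cis isomer. Acid-induced ionisation of that allylic alcohol by the cationic catalyst is a second risk. The fallback removes the in-plane hydroxyl from play by hydrogenating before the C3 carbon is reduced. Setting out from 11, Me2AlN(OMe)Me (from Me3Al and N,O-dimethylhydroxylamine hydrochloride) should open the lactone to the hydroxy amide (4S,5S)-4-(hydroxymethyl)-N-methoxy-N-methyl-2,5-bis[4-(methanesulfonyloxy)-3-methoxyphenyl]-4,5-dihydrofuran-3-carboxamide F2. Its carbonyl is conjugated with the alkene and cannot reach a metal bound to it, so the C4 hydroxymethyl is the only directing group. Hydrogenation with [Ir(cod)(PCy3)(py)]PF6 under higher hydrogen pressure, needed because the alkene is now electron-poor, should give the saturated amide (2S,3R,4S,5S)-4-(hydroxymethyl)-N-methoxy-N-methyl-2,5-bis[4-(methanesulfonyloxy)-3-methoxyphenyl]oxolane-3-carboxamide F3. i-Bu2AlH followed by NaBH4 in the same flask then reduces the amide to the hydroxymethyl group. The route is rejoined at 13, and steps 8 and 9 are replaced.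

Step 10. The most likely failure is opening of a benzylic ring C–O bond through a quinone methide once the para phenoxide is formed in warm hydroxide, with epimerisation at C2 or C5; incomplete sulfonate cleavage that calls for harsher heating would make this worse. The fallback changes the cleavage mechanism to a cold elimination. Setting out from 13, both hydroxyls are silylated (t-BuMe2SiCl, imidazole) to the bis(silyl ether) {(2S,3S,4S,5S)-3,4-bis[(tert-butyldimethylsilyloxy)methyl]oxolane-2,5-diyl}bis(2-methoxy-4,1-phenylene) dimethanesulfonate F4. The silyl groups are needed so that no alkoxide can trap sulfene. LiN(i-Pr)2 in THF at −78 to 0 °C deprotonates the sulfonate methyl groups, sulfene is lost, and the bis-phenol 4,4'-{(2S,3S,4S,5S)-3,4-bis[(tert-butyldimethylsilyloxy)methyl]oxolane-2,5-diyl}bis(2-methoxyphenol) F5 should result. HF·pyridine then removes the silyl groups. The route is rejoined at 14.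

Step 4. The most likely failure is migration of the aryl group instead of hydride in the diazonium adduct, a known weakness of aromatic aldehydes in this homologation, which would lower the amount of β-keto ester. The fallback builds the same bond by acylation of a malonate. Setting out from 2, Pinnick oxidation (NaClO2, NaH2PO4, 2-methylbut-2-ene) gives 4-(methanesulfonyloxy)-3-methoxybenzoic acid F6. Carbonyldiimidazole converts it into the imidazolide 4-(1H-imidazole-1-carbonyl)-2-methoxyphenyl methanesulfonate F7. The magnesium salt of monoethyl malonate (potassium ethyl malonate, MgCl2, Et3N) is then C-acylated and loses CO2 (Masamune–Brooks homologation). These conditions are only weakly basic. The route is rejoined at 7.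

## Further compounds

F1 | step 7 | (3aR,4R)-4,6-bis[4-(methanesulfonyloxy)-3-methoxyphenyl]-3a,4-dihydro-1H,3H-furo[3,4-c]furan-1-one (enantiomer of 11) | COc1cc(ccc1OS(C)(=O)=O)C=1O[C@@H](c3ccc(OS(C)(=O)=O)c(OC)c3)[C@H]2COC(=O)C2=1
F2 | step 9 | (4S,5S)-4-(hydroxymethyl)-N-methoxy-N-methyl-2,5-bis[4-(methanesulfonyloxy)-3-methoxyphenyl]-4,5-dihydrofuran-3-carboxamide | COc1cc(ccc1OS(C)(=O)=O)C=1O[C@H](c2ccc(OS(C)(=O)=O)c(OC)c2)[C@H](CO)C=1C(=O)N(C)OC
F3 | step 9 | (2S,3R,4S,5S)-4-(hydroxymethyl)-N-methoxy-N-methyl-2,5-bis[4-(methanesulfonyloxy)-3-methoxyphenyl]oxolane-3-carboxamide | COc1cc(ccc1OS(C)(=O)=O)[C@H]1O[C@H](c2ccc(OS(C)(=O)=O)c(OC)c2)[C@H](CO)[C@H]1C(=O)N(C)OC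
F4 | step 10 | {(2S,3S,4S,5S)-3,4-bis[(tert-butyldimethylsilyloxy)methyl]oxolane-2,5-diyl}bis(2-methoxy-4,1-phenylene) dimethanesulfonate | COc1cc(ccc1OS(C)(=O)=O)[C@H]1O[C@H](c2ccc(OS(C)(=O)=O)c(OC)c2)[C@H](CO[Si](C)(C)C(C)(C)C)[C@H]1CO[Si](C)(C)C(C)(C)C
F5 | step 10 | 4,4'-{(2S,3S,4S,5S)-3,4-bis[(tert-butyldimethylsilyloxy)methyl]oxolane-2,5-diyl}bis(2-methoxyphenol) | COc1cc(ccc1O)[C@H]1O[C@H](c2ccc(O)c(OC)c2)[C@H](CO[Si](C)(C)C(C)(C)C)[C@H]1CO[Si](C)(C)C(C)(C)C
F6 | step 4 | 4-(methanesulfonyloxy)-3-methoxybenzoic acid | COc1cc(C(=O)O)ccc1OS(C)(=O)=O
F7 | step 4 | 4-(1H-imidazole-1-carbonyl)-2-methoxyphenyl methanesulfonate | COc1cc(C(=O)n2ccnc2)ccc1OS(C)(=O)=O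
A1 | alternative 1 | (3R,4R)-N3,N4-di(quinolin-8-yl)oxolane-3,4-dicarboxamide | C1OC[C@H](C(=O)Nc2cccc3cccnc23)[C@H]1C(=O)Nc1cccc2cccnc12
A2 | alternative 1 | 4-iodo-2-methoxyphenyl acetate | COc1cc(I)ccc1OC(C)=O
A3 | alternative 1 | (2S,3R,4R,5S)-2,5-bis(4-acetoxy-3-methoxyphenyl)-N3,N4-di(quinolin-8-yl)oxolane-3,4-dicarboxamide | COc1cc(ccc1OC(C)=O)[C@H]1O[C@H](c2ccc(OC(C)=O)c(OC)c2)[C@H](C(=O)Nc2cccc3cccnc23)[C@H]1C(=O)Nc1cccc2cccnc12
A4 | alternative 2 | (2E,4E)-1,6-bis{[4-(tert-butyldimethylsilyloxy)-3-methoxyphenyl]methoxy}hexa-2,4-diene | COc1cc(COC/C=C/C=C/COCc2ccc(O[Si](C)(C)C(C)(C)C)c(OC)c2)ccc1O[Si](C)(C)C(C)(C)C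
A5 | alternative 2 | (1S,2R,3R,4S)-1,4-bis[4-(tert-butyldimethylsilyloxy)-3-methoxyphenyl]-2,3-diethenylbutane-1,4-diol | COc1cc(ccc1O[Si](C)(C)C(C)(C)C)[C@@H](O)[C@H](C=C)[C@@H](C=C)[C@H](O)c1ccc(O[Si](C)(C)C(C)(C)C)c(OC)c1
A6 | alternative 3 | (1S,2S)-1,4-bis[4-(benzyloxy)-3-methoxyphenyl]-2-[(tert-butyldimethylsilyloxy)methyl]but-3-yn-1-ol | COc1cc(ccc1OCc1ccccc1)C#C[C@@H](CO[Si](C)(C)C(C)(C)C)[C@H](O)c1ccc(OCc2ccccc2)c(OC)c1
A7 | alternative 3 | carbon monoxide | [C-]#[O+]
A8 | alternative 3 | methyl (4S,5S)-2,5-bis[4-(benzyloxy)-3-methoxyphenyl]-4-[(tert-butyldimethylsilyloxy)methyl]-4,5-dihydrofuran-3-carboxylate | COc1cc(ccc1OCc1ccccc1)C=1O[C@H](c2ccc(OCc3ccccc3)c(OC)c2)[C@H](CO[Si](C)(C)C(C)(C)C)C=1C(=O)OC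
A9 | alternative 3 | {(4S,5S)-2,5-bis[4-(benzyloxy)-3-methoxyphenyl]-4,5-dihydrofuran-3,4-diyl}dimethanol | COc1cc(ccc1OCc1ccccc1)C=1O[C@H](c2ccc(OCc3ccccc3)c(OC)c2)[C@H](CO)C=1CO
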